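## Analysis of the target

The target 15 is a linear tri-depside of three gallic acid units. Ring A carries the free carboxylic acid and is acylated at O4 by the carboxyl group of ring B. Ring B is acylated at O3 by the carboxyl group of ring C, and ring C keeps all three hydroxyls. There is no stereocentre, so the whole problem is constitutional: which of three neighbouring oxygens on ring A and on ring B carries the acyl group. The two aryl esters are the sensitive groups. They are cleaved by bases and nucleophiles, and they can shift to a neighbouring free phenol oxygen through a five-membered tetrahedral intermediate. The free pyrogallol and catechol units are also oxidised easily once deprotonated. The difficulty is that seven hydroxyls of similar reactivity must stay free while O4 of ring A and O3 of ring B are picked out, and the last deprotection must not move either acyl group. The strategy rests on the five hydroxyls that play no part in this choice: C3 and C5 of ring A, C5 of ring B, and C3 and C5 of ring C. Each sits ortho to an oxygen that is already fixed and can be carried as bromine until the end. Rings A and C are then simple mono-functional 2,6-dibromo phenol and acid units, and ring B is a bromocatechol whose two oxygens differ clearly in acidity.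

## Retrosynthetic reasoning

15 ⇒ 14. The last bonds cut are three benzyl–oxygen bonds: the ethers at O4 of ring B and O4 of ring C, and the benzyl ester of ring A. Hydrogenolysis needs no acid, base or nucleophile, so the two depside esters of 15 meet nothing that could cleave or shift them. One kind of protecting group for the acid and both ethers keeps this to a single operation.

14 ⇒ 12 (through 13). The five aryl C–O bonds at C3 and C5 of ring A, C5 of ring B, and C3 and C5 of ring C are traced back to C–Br bonds. These oxygens carry no acyl group and would otherwise have to be told apart from their neighbours; as bromine they are silent during both esterifications. The forward reaction must replace all five bromines by hydroxyl near neutrality: palladium-catalysed borylation to 13, then oxidation of the five C–B bonds without isolating 13. In 14 no two free hydroxyls are adjacent, because O4 of rings B and C is benzylated and O4 of ring A is acylated, so the oxidant meets no catechol.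

12 ⇒ 11 + 2. The ester bond between the ring B carbonyl and O4 of ring A is cut next. Phenol 2 has a single hydroxyl, so the para linkage on ring A follows from constitution and not from selectivity. This phenol is hindered by two bromines and is weakly nucleophilic, so the forward step uses the acid chloride 11, made in the flask from acid 10.

10 ⇒ 9. The carboxyl carbon of ring B is taken back to a formyl group. The aldehyde passes through the first esterification unprotected and is oxidised afterwards under weakly acidic conditions. Ring B therefore needs no second, orthogonal ester.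

9 ⇒ 5 + 8. The ester bond between the ring C carbonyl and O3 of ring B is cut. Each partner has one reactive group: 5 one carboxyl, 8 one hydroxyl. Joining ring C to ring B first puts the unhindered esterification early and leaves the activated ester at ring A to be made immediately before the key step.

8 ⇒ 7 ⇒ 6. The benzyl–O4 bond and then the methyl–O3 bond of ring B are cut. Compound 6 supplies the ring B skeleton with bromine at C5, the aldehyde at C1 and both oxygens. The forward benzylation must choose O4 of catechol 7. O4 is para to the formyl group and ortho to bromine, so it is the more acidic oxygen and a weak base forms its monoanion.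

5 ⇒ 4 ⇒ 3, and 2 ⇒ 1. Ring C acid 5 comes from 3 by benzylation of both acidic sites and hydrolysis of ester 4 in the same flask. For 2 the two C–Br bonds are cut instead, back to 1. Monobenzylation of 3 at the carboxyl group alone is unreliable, because its phenol lies between two bromines and para to the carboxyl group and is about as acidic as the acid. Bromination of 1 can only go ortho to the hydroxyl.

## Alternatives that were turned down

Alternative 1: Ring A is built from acyclic pieces by cutting its C2–C3 and C5–C6 bonds. This gives 1,3-bis(benzyloxy)propan-2-one A2 (C3, C4 and C5 with their oxygens) and the benzyl-ester-bearing vinamidinium salt A3 (C2, C1 and C6). In the forward step KOtBu forms the enolate of A2, which adds to one iminium end of A3. Loss of dimethylamine, a second condensation at the other α-carbon and a second loss of amine close the ring as benzyl 3,5-bis(benzyloxy)-4-hydroxybenzoate A1.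
- For: A1 emerges with O4 free and O3 and O5 benzylated, which is laborious to achieve on a preformed trihydroxybenzoate, and no halogen chemistry is needed.
- Against: the step makes one building block and none of the ester connectivity. Rings B and C still need differentiated protected forms, two esterifications and a deprotection. The α-benzyloxy ketone A2 is a weak carbon acid that can self-condense, and tert-butoxide can exchange the benzyl ester.
- Comparison: this route is stronger late on, because every phenol stays capped until hydrogenolysis and no multi-site catalysis is needed. The chosen strategy offers purchased aromatic rings, no regioselective protection of any triol, and a much shorter path to the key precursor.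

Alternative 2: The carbonyl carbon between rings B and A is removed, cutting both the ring B C1–carbonyl bond and the carbonyl–O4 bond of ring A. The pieces are the ring B bromide A5 (which already carries ring C), carbon monoxide A6 and phenol A1. In the forward step zerovalent palladium, formed from Pd(OAc)2 and Xantphos, inserts into the C–Br bond of A5. A6 inserts to give an acyl–palladium species, and the phenoxide of A1 (Et3N) captures it to give the ketal-protected depside A4.
- For: the hindered ester and the carboxyl carbon are made in one event, all seven oxygens are already in place, metal chemistry acts at one site only, and the ketal and benzyl groups of A4 all fall to hydrogenolysis.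
- Against: A5 needs a bromopyrogallol with its three oxygens differentiated and A1 needs a differentiated ring A, so two regioselective protection sequences are required. A1 is flanked by two benzyloxy groups and should capture the acyl–palladium slowly, so reduction and hydrolysis can compete. Warm amine and phenoxide may exchange the existing ester between rings B and C.
- Comparison: this route is stronger in placing the late risk on one bond instead of five. The chosen strategy avoids all triol differentiation, uses one protecting group type, and reaches its precursor in seven steps from three cheap monoaromatic compounds.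

Alternative 3: Ring B is built by cutting its C1–C6 and C2–C3 bonds. The pieces are 3,4-bis(benzyloxy)furan A8 (C3 to C6 with the three oxygens) and the propiolate ester A9 of the ring A phenol (C1, C2 and the carbonyl). In the forward step the electron-rich furan A8 adds to the alkyne of A9 in a Diels–Alder reaction. ZnI2 or BF3·OEt2 then opens the oxygen bridge, and aromatisation gives the phenol A7.
- For: ring B emerges with O3 as its only free hydroxyl and with ring A already attached, so the regiochemistry of ring B is set by construction.
- Against: A8 is an acid-labile diene that itself takes several steps. A9 presupposes A1 and is an aryl propiolate open to conjugate addition. The direction of bridge opening, which decides whether the hydroxyl ends meta or ortho to the carbonyl, is steered only by the polarisation of the unsaturated ester. A Lewis acid acts next to an aryl ester. Attachment of ring C and deprotection still follow.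
- Comparison: this route is as strong as or stronger than the chosen one in keeping all phenols capped until the end. The chosen strategy offers a far shorter sequence and a ring B unit reached in two steps from a commercial aldehyde.

Key step: step 8

Remark on the chemistry: the ring A depside is taken to be at O4 as drawn. Aryl esters of this kind can shift to a neighbouring free phenol oxygen in basic or protic media, so every operation after step 7 is kept neutral to weakly acidic.

## Route

Step 1
Reactants: 1 benzyl 4-hydroxybenzoate
Product: 2 benzyl 3,5-dibromo-4-hydroxybenzoate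
Conditions: Br2 (2.1 equiv), NaOAc, AcOH, rt
Reagents that add atoms: bromine, BrBr
Why: Electrophilic aromatic bromination; the hydroxyl directs to its two ortho positions (para is blocked), the benzyl ester ring is far less activated, and NaOAc takes up HBr so the benzyl ester is not cleaved.

Step 2
Reactants: 3 3,5-dibromo-4-hydroxybenzoic acid
Product: 5 4-(benzyloxy)-3,5-dibromobenzoic acid, via benzyl ester 4 (not isolated)
Conditions: BnBr (2.3 equiv), K2CO3, DMF, 60 °C; then 2 M NaOH, MeOH, 60 °C; HCl
Reagents that add atoms: benzyl bromide, BrCc1ccccc1; sodium hydroxide, [Na+].[OH-] (its oxygen enters the carboxyl group when ester 4 is cleaved at the acyl–oxygen bond)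
Why: Williamson etherification of the phenoxide and alkylation of the carboxylate give 4; saponification then frees the acid, and the aryl benzyl ether is inert to hydroxide.

Step 3
Reactants: 6 5-bromovanillin (3-bromo-4-hydroxy-5-methoxybenzaldehyde)
Product: 7 3-bromo-4,5-dihydroxybenzaldehyde
Conditions: BBr3 (2.5 equiv), CH2Cl2, −78 °C → rt; H2O
Reagents that add atoms: none
Why: Lewis-acid cleavage of an aryl methyl ether; boron binds the ether oxygen, bromide attacks the methyl group, and hydrolysis returns the catechol and the aldehyde.

Step 4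
Reactants: 7 3-bromo-4,5-dihydroxybenzaldehyde
Product: 8 4-(benzyloxy)-3-bromo-5-hydroxybenzaldehyde
Conditions: BnBr (1.05 equiv), NaHCO3, NaI (cat.), DMF, 40 °C
Reagents that add atoms: benzyl bromide, BrCc1ccccc1
Why: Regioselective Williamson etherification; hydrogencarbonate ionises only O4, which is para to the formyl group and ortho to bromine, as in the known selective 4-O-alkylation of 3,4-dihydroxybenzaldehydes.

Step 5
Reactants: 5 4-(benzyloxy)-3,5-dibromobenzoic acid; 8 4-(benzyloxy)-3-bromo-5-hydroxybenzaldehyde
Product: 9 2-(benzyloxy)-3-bromo-5-formylphenyl 4-(benzyloxy)-3,5-dibromobenzoate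
Conditions: EDC·HCl, DMAP (cat.), CH2Cl2, 0 °C → rt
Reagents that add atoms: none
Why: Steglich esterification; the O-acylisourea of 5 passes its acyl group through the acylpyridinium ion to the only hydroxyl of 8, and the carboxyl group of 5 is unhindered because its bromines are meta.

Step 6
Reactants: 9 2-(benzyloxy)-3-bromo-5-formylphenyl 4-(benzyloxy)-3,5-dibromobenzoate
Product: 10 4-(benzyloxy)-3-bromo-5-{[4-(benzyloxy)-3,5-dibromobenzoyl]oxy}benzoic acid
Conditions: NaClO2, NaH2PO4, 2-methyl-2-butene, t-BuOH/THF/H2O, rt
Reagents that add atoms: sodium chlorite, [Na+].[O-]Cl=O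
Why: Pinnick oxidation; chlorous acid adds to the aldehyde and fragments to the acid, the alkene scavenges HOCl, and the weakly acidic medium leaves the aryl ester and benzyl ethers intact.

Step 7
Reactants: 10 4-(benzyloxy)-3-bromo-5-{[4-(benzyloxy)-3,5-dibromobenzoyl]oxy}benzoic acid; 2 benzyl 3,5-dibromo-4-hydroxybenzoate
Product: 12 benzyl 4-{[4-(benzyloxy)-3-bromo-5-{[4-(benzyloxy)-3,5-dibromobenzoyl]oxy}benzoyl]oxy}-3,5-dibromobenzoate, via acid chloride 11 (not isolated)
Conditions: (COCl)2, DMF (cat.), CH2Cl2, rt; evaporation; then 2, Et3N, DMAP (cat.), CH2Cl2, 0 °C → rt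
Reagents that add atoms: oxalyl chloride, O=C(Cl)C(=O)Cl (gives the chlorine of intermediate 11; none of its atoms remains in 12)
Why: Acylation of a phenol by an acid chloride under nucleophilic catalysis; the hindered, acidic phenol 2 is fully ionised by Et3N and needs the most reactive acyl donor, and its single hydroxyl fixes the linkage at O4 of ring A.

Step 8
Reactants: 12 benzyl 4-{[4-(benzyloxy)-3-bromo-5-{[4-(benzyloxy)-3,5-dibromobenzoyl]oxy}benzoyl]oxy}-3,5-dibromobenzoate
Product: 14 benzyl 4-{[4-(benzyloxy)-3-hydroxy-5-{[4-(benzyloxy)-3,5-dihydroxybenzoyl]oxy}benzoyl]oxy}-3,5-dihydroxybenzoate, via pentakis-boronate 13 (not isolated)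
Conditions: B2pin2 (7.5 equiv), Pd(dppf)Cl2·CH2Cl2 (25 mol %), KOAc (15 equiv), 1,4-dioxane, 85 °C; filtration through diatomaceous earth; then 30% H2O2, pH 7 phosphate buffer, THF, 0 °C → rt; Na2S2O3
Reagents that add atoms: bis(pinacolato)diboron, CC1(C)OB(OC1(C)C)B1OC(C)(C)C(C)(C)O1 (gives the boryl groups of intermediate 13; none of its atoms remains in 14); hydrogen peroxide, OO (the five new phenolic oxygens)
Why: This is Miyaura borylation followed by oxidative hydroxylation of the arylboronates, a known conversion of an aryl bromide into a phenol, here run at five sites of one molecule. Pd(dppf)Cl2 is reduced in the flask to zerovalent palladium, which inserts into each C–Br bond; bromide on the resulting divalent palladium is exchanged for acetate, the Pd–O bond takes a boryl group from B2pin2, and reductive elimination forms the C–B bond, so 13 results after five such cycles. In the second stage hydroperoxide adds to each boron, the aryl group shifts from boron to oxygen with loss of hydroxide, and hydrolysis of the borate frees the phenol. No ring is closed and no stereocentre is formed; each new oxygen takes the position of the bromine it replaces. The step needs chemoselectivity for C–Br over the two aryl esters, the benzyl ester and the benzyl ethers: KOAc is too weak a base to cleave esters or to start Suzuki coupling between boronate and bromide sites, and insertion into C–Br is much faster than into an ester C–O bond. Each bromine has a hydrogen on one side and an oxygen substituent on the other, so no site is doubly hindered. Oxidation at pH 7 and 0 °C keeps the new phenols of ring A protonated, which holds the ring B acyl group on O4, and no free catechol is exposed to the peroxide because O4 of rings B and C is benzylated. Palladium black is filtered off first because it decomposes H2O2.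

Step 9
Reactants: 14 benzyl 4-{[4-(benzyloxy)-3-hydroxy-5-{[4-(benzyloxy)-3,5-dihydroxybenzoyl]oxy}benzoyl]oxy}-3,5-dihydroxybenzoate
Product: 15 4-{[3,4-dihydroxy-5-(3,4,5-trihydroxybenzoyloxy)benzoyl]oxy}-3,5-dihydroxybenzoic acid
Conditions: H2 (1 atm), 10% Pd/C, THF, rt; filtration under argon
Reagents that add atoms: none
Why: Catalytic hydrogenolysis of two aryl benzyl ethers and one benzyl ester; the neutral, aprotic medium should leave both depside esters in place and the aromatic rings unreduced.

## Compound list

1 | benzyl 4-hydroxybenzoate | O=C(OCc1ccccc1)c1ccc(O)cc1 | starting material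
2 | benzyl 3,5-dibromo-4-hydroxybenzoate | O=C(OCc1ccccc1)c1cc(Br)c(O)c(Br)c1 | intermediate
3 | 3,5-dibromo-4-hydroxybenzoic acid | O=C(O)c1cc(Br)c(O)c(Br)c1 | starting material
4 | benzyl 4-(benzyloxy)-3,5-dibromobenzoate | O=C(OCc1ccccc1)c1cc(Br)c(OCc2ccccc2)c(Br)c1 | intermediate (not isolated)
5 | 4-(benzyloxy)-3,5-dibromobenzoic acid | O=C(O)c1cc(Br)c(OCc2ccccc2)c(Br)c1 | intermediate
6 | 5-bromovanillin (3-bromo-4-hydroxy-5-methoxybenzaldehyde) | COc1cc(C=O)cc(Br)c1O | starting material
7 | 3-bromo-4,5-dihydroxybenzaldehyde | O=Cc1cc(O)c(O)c(Br)c1 | intermediate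
8 | 4-(benzyloxy)-3-bromo-5-hydroxybenzaldehyde | O=Cc1cc(O)c(OCc2ccccc2)c(Br)c1 | intermediate
9 | 2-(benzyloxy)-3-bromo-5-formylphenyl 4-(benzyloxy)-3,5-dibromobenzoate | O=Cc1cc(Br)c(OCc2ccccc2)c(OC(=O)c2cc(Br)c(OCc3ccccc3)c(Br)c2)c1 | intermediate
10 | 4-(benzyloxy)-3-bromo-5-{[4-(benzyloxy)-3,5-dibromobenzoyl]oxy}benzoic acid | O=C(O)c1cc(Br)c(OCc2ccccc2)c(OC(=O)c2cc(Br)c(OCc3ccccc3)c(Br)c2)c1 | intermediate
11 | 4-(benzyloxy)-3-bromo-5-{[4-(benzyloxy)-3,5-dibromobenzoyl]oxy}benzoyl chloride | O=C(Cl)c1cc(Br)c(OCc2ccccc2)c(OC(=O)c2cc(Br)c(OCc3ccccc3)c(Br)c2)c1 | intermediate (not isolated)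
12 | benzyl 4-{[4-(benzyloxy)-3-bromo-5-{[4-(benzyloxy)-3,5-dibromobenzoyl]oxy}benzoyl]oxy}-3,5-dibromobenzoate (pentabromo depside) | O=C(OCc1ccccc1)c1cc(Br)c(OC(=O)c2cc(Br)c(OCc3ccccc3)c(OC(=O)c3cc(Br)c(OCc4ccccc4)c(Br)c3)c2)c(Br)c1 | intermediate
13 | pentakis(4,4,5,5-tetramethyl-1,3,2-dioxaborolan-2-yl) analogue of 12, with a boryl group in place of each bromine | O=C(OCc1ccccc1)c1cc(B2OC(C)(C)C(C)(C)O2)c(OC(=O)c2cc(B3OC(C)(C)C(C)(C)O3)c(OCc3ccccc3)c(OC(=O)c3cc(B4OC(C)(C)C(C)(C)O4)c(OCc4ccccc4)c(B4OC(C)(C)C(C)(C)O4)c3)c2)c(B2OC(C)(C)C(C)(C)O2)c1 | intermediate (not isolated)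
14 | benzyl 4-{[4-(benzyloxy)-3-hydroxy-5-{[4-(benzyloxy)-3,5-dihydroxybenzoyl]oxy}benzoyl]oxy}-3,5-dihydroxybenzoate | O=C(OCc1ccccc1)c1cc(O)c(OC(=O)c2cc(O)c(OCc3ccccc3)c(OC(=O)c3cc(O)c(OCc4ccccc4)c(O)c3)c2)c(O)c1 | intermediate
15 | 4-{[3,4-dihydroxy-5-(3,4,5-trihydroxybenzoyloxy)benzoyl]oxy}-3,5-dihydroxybenzoic acid | O=C(O)c1cc(O)c(OC(=O)c2cc(O)c(O)c(OC(=O)c3cc(O)c(O)c(O)c3)c2)c(O)c1 | target

## Step count and least certain steps

Total step count: 9. Longest linear sequence: 7 steps (steps 3 to 9, from 6 to 15).

**Step 8 (key step).** Several processes can fail here: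
- Five conversions must all succeed on one molecule, so reductive loss of bromine or protodeboronation at a single site would lower the number of oxygens and make separation hard.
- During the hot borylation stage acetate may attack the ester between rings A and B, which is activated while ring A still carries its two bromines.
- During oxidation hydroperoxide may cleave an aryl ester, or the ring B acyl group may shift from O4 to a newly freed neighbouring oxygen of ring A.
- Coupling between boronate and bromide sites would give oligomers.

If only the oxidation stage fails, aqueous KHSO5 in acetone is an oxidant that works on the acidic side. The fallback proper brings ring A in with its oxygens already in place. It sets out from 2 and 10 and comes back at 15.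
- Phenol 2 is protected with MOMCl and i-Pr2NEt as benzyl 3,5-dibromo-4-(methoxymethoxy)benzoate F1.
- Twofold borylation (B2pin2, Pd(dppf)Cl2, KOAc), on a substrate without aryl esters, gives benzyl 4-(methoxymethoxy)-3,5-bis(4,4,5,5-tetramethyl-1,3,2-dioxaborolan-2-yl)benzoate F2. Oxidation with H2O2 gives benzyl 3,5-dihydroxy-4-(methoxymethoxy)benzoate F3.
- BnBr and K2CO3 give benzyl 3,5-bis(benzyloxy)-4-(methoxymethoxy)benzoate F4. Aqueous HCl in THF frees benzyl 3,5-bis(benzyloxy)-4-hydroxybenzoate F5.
- Acylation of F5 with 11 (from 10, as in step 7) gives the tribromo depside benzyl 3,5-bis(benzyloxy)-4-{[4-(benzyloxy)-3-bromo-5-{[4-(benzyloxy)-3,5-dibromobenzoyl]oxy}benzoyl]oxy}benzoate F6. Its ring A ester is no longer activated.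
- Threefold borylation gives the tris-boronate analogue of F6 F7, and buffered H2O2 gives benzyl 3,5-bis(benzyloxy)-4-{[4-(benzyloxy)-3-hydroxy-5-{[4-(benzyloxy)-3,5-dihydroxybenzoyl]oxy}benzoyl]oxy}benzoate F8. None of its new phenols is next to an ester oxygen.
- Hydrogenolysis of the five benzyl groups of F8 (H2, Pd/C, THF) gives 15.

**Step 4.** Benzylation may lose its regioselectivity: the hindered O4 phenoxide may react slowly, so alkylation at O5 or at both oxygens competes. The fallback makes ring B from the symmetric ring C acid, so no choice between oxygens arises. It sets out from 5 and comes back at 10.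
- Acid 5 is converted with Boc2O, DMAP and t-BuOH into tert-butyl 4-(benzyloxy)-3,5-dibromobenzoate F9.
- One bromine–magnesium exchange with i-PrMgCl·LiCl in THF at −20 °C gives [2-(benzyloxy)-3-bromo-5-(tert-butoxycarbonyl)phenyl]magnesium chloride F10. B(OMe)3 traps it as dimethyl [2-(benzyloxy)-3-bromo-5-(tert-butoxycarbonyl)phenyl]boronate F11.
- H2O2 in AcOH oxidises F11 to tert-butyl 4-(benzyloxy)-3-bromo-5-hydroxybenzoate F12.
- Steglich esterification of F12 with a second portion of 5 gives tert-butyl 4-(benzyloxy)-3-bromo-5-{[4-(benzyloxy)-3,5-dibromobenzoyl]oxy}benzoate F13.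
- TFA in CH2Cl2 removes the tert-butyl group and gives 10.

**Step 7.** Acylation of the hindered, weakly nucleophilic phenoxide of 2 may be slow. DMAP could then exchange the ester between rings B and C before the new ester has formed. The fallback reverses the order of the two esterifications, so the hindered one is run first, with a simple acid chloride in excess and no other aryl ester present. It sets out from 8 and comes back at 12.
- TBSCl and imidazole give 4-(benzyloxy)-3-bromo-5-[(tert-butyldimethylsilyl)oxy]benzaldehyde F14.
- Pinnick oxidation gives 4-(benzyloxy)-3-bromo-5-[(tert-butyldimethylsilyl)oxy]benzoic acid F15, and (COCl)2 gives 4-(benzyloxy)-3-bromo-5-[(tert-butyldimethylsilyl)oxy]benzoyl chloride F16.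
- The sodium phenoxide of 2 (NaH, THF) is acylated by F16 to benzyl 4-{[4-(benzyloxy)-3-bromo-5-[(tert-butyldimethylsilyl)oxy]benzoyl]oxy}-3,5-dibromobenzoate F17.
- HF·pyridine removes the silyl group to give benzyl 4-{[4-(benzyloxy)-3-bromo-5-hydroxybenzoyl]oxy}-3,5-dibromobenzoate F18.
- Esterification of F18 with 5 (EDC·HCl, catalytic DMAP, 0 °C) gives 12.

**Step 9.** Once O4 of ring B and the benzyl ester are cleaved, 15 has free phenols beside both depside esters. Traces of base on the catalyst support or a protic co-solvent could cause acyl shift from O3 to O4 on ring B or from O4 to O3 on ring A. The pyrogallol units can also oxidise in air during filtration. The fallback replaces hydrogenolysis by Lewis-acid debenzylation, in which no phenoxide can form: BCl3 with pentamethylbenzene as benzyl cation scavenger in CH2Cl2 at −78 °C, followed by a cold aqueous quench. It sets out from 14 and comes back at 15 and makes no new compound.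

## Further compounds

F1 | step 8 | benzyl 3,5-dibromo-4-(methoxymethoxy)benzoate | COCOc1c(Br)cc(C(=O)OCc2ccccc2)cc1Br
F2 | step 8 | benzyl 4-(methoxymethoxy)-3,5-bis(4,4,5,5-tetramethyl-1,3,2-dioxaborolan-2-yl)benzoate | COCOc1c(B2OC(C)(C)C(C)(C)O2)cc(C(=O)OCc2ccccc2)cc1B1OC(C)(C)C(C)(C)O1
F3 | step 8 | benzyl 3,5-dihydroxy-4-(methoxymethoxy)benzoate | COCOc1c(O)cc(C(=O)OCc2ccccc2)cc1O
F4 | step 8 | benzyl 3,5-bis(benzyloxy)-4-(methoxymethoxy)benzoate | COCOc1c(OCc2ccccc2)cc(C(=O)OCc2ccccc2)cc1OCc1ccccc1
F5 | step 8 | benzyl 3,5-bis(benzyloxy)-4-hydroxybenzoate | O=C(OCc1ccccc1)c1cc(OCc2ccccc2)c(O)c(OCc2ccccc2)c1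
F6 | step 8 | benzyl 3,5-bis(benzyloxy)-4-{[4-(benzyloxy)-3-bromo-5-{[4-(benzyloxy)-3,5-dibromobenzoyl]oxy}benzoyl]oxy}benzoate | O=C(OCc1ccccc1)c1cc(OCc2ccccc2)c(OC(=O)c2cc(Br)c(OCc3ccccc3)c(OC(=O)c3cc(Br)c(OCc4ccccc4)c(Br)c3)c2)c(OCc2ccccc2)c1
F7 | step 8 | tris(4,4,5,5-tetramethyl-1,3,2-dioxaborolan-2-yl) analogue of F6, with a boryl group in place of each bromine | O=C(OCc1ccccc1)c1cc(OCc2ccccc2)c(OC(=O)c2cc(B3OC(C)(C)C(C)(C)O3)c(OCc3ccccc3)c(OC(=O)c3cc(B4OC(C)(C)C(C)(C)O4)c(OCc4ccccc4)c(B4OC(C)(C)C(C)(C)O4)c3)c2)c(OCc2ccccc2)c1
F8 | step 8 | benzyl 3,5-bis(benzyloxy)-4-{[4-(benzyloxy)-3-hydroxy-5-{[4-(benzyloxy)-3,5-dihydroxybenzoyl]oxy}benzoyl]oxy}benzoate | O=C(OCc1ccccc1)c1cc(OCc2ccccc2)c(OC(=O)c2cc(O)c(OCc3ccccc3)c(OC(=O)c3cc(O)c(OCc4ccccc4)c(O)c3)c2)c(OCc2ccccc2)c1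
F9 | step 4 | tert-butyl 4-(benzyloxy)-3,5-dibromobenzoate | CC(C)(C)OC(=O)c1cc(Br)c(OCc2ccccc2)c(Br)c1
F10 | step 4 | [2-(benzyloxy)-3-bromo-5-(tert-butoxycarbonyl)phenyl]magnesium chloride | CC(C)(C)OC(=O)c1cc(Br)c(OCc2ccccc2)c([Mg]Cl)c1
F11 | step 4 | dimethyl [2-(benzyloxy)-3-bromo-5-(tert-butoxycarbonyl)phenyl]boronate | CC(C)(C)OC(=O)c1cc(Br)c(OCc2ccccc2)c(B(OC)OC)c1
F12 | step 4 | tert-butyl 4-(benzyloxy)-3-bromo-5-hydroxybenzoate | CC(C)(C)OC(=O)c1cc(O)c(OCc2ccccc2)c(Br)c1
F13 | step 4 | tert-butyl 4-(benzyloxy)-3-bromo-5-{[4-(benzyloxy)-3,5-dibromobenzoyl]oxy}benzoate | CC(C)(C)OC(=O)c1cc(Br)c(OCc2ccccc2)c(OC(=O)c2cc(Br)c(OCc3ccccc3)c(Br)c2)c1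
F14 | step 7 | 4-(benzyloxy)-3-bromo-5-[(tert-butyldimethylsilyl)oxy]benzaldehyde | O=Cc1cc(Br)c(OCc2ccccc2)c(O[Si](C)(C)C(C)(C)C)c1
F15 | step 7 | 4-(benzyloxy)-3-bromo-5-[(tert-butyldimethylsilyl)oxy]benzoic acid | O=C(O)c1cc(Br)c(OCc2ccccc2)c(O[Si](C)(C)C(C)(C)C)c1
F16 | step 7 | 4-(benzyloxy)-3-bromo-5-[(tert-butyldimethylsilyl)oxy]benzoyl chloride | O=C(Cl)c1cc(Br)c(OCc2ccccc2)c(O[Si](C)(C)C(C)(C)C)c1
F17 | step 7 | benzyl 4-{[4-(benzyloxy)-3-bromo-5-[(tert-butyldimethylsilyl)oxy]benzoyl]oxy}-3,5-dibromobenzoate | O=C(OCc1ccccc1)c1cc(Br)c(OC(=O)c2cc(Br)c(OCc3ccccc3)c(O[Si](C)(C)C(C)(C)C)c2)c(Br)c1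
F18 | step 7 | benzyl 4-{[4-(benzyloxy)-3-bromo-5-hydroxybenzoyl]oxy}-3,5-dibromobenzoate | O=C(OCc1ccccc1)c1cc(Br)c(OC(=O)c2cc(Br)c(OCc3ccccc3)c(O)c2)c(Br)c1
F0 | step 9 | none | none
A1 | alternative 1 | benzyl 3,5-bis(benzyloxy)-4-hydroxybenzoate | O=C(OCc1ccccc1)c1cc(OCc2ccccc2)c(O)c(OCc2ccccc2)c1
A2 | alternative 1 | 1,3-bis(benzyloxy)propan-2-one | O=C(COCc1ccccc1)COCc1ccccc1
A3 | alternative 1 | 2-(benzyloxycarbonyl)-1,3-bis(dimethylamino)trimethinium hexafluorophosphate | CN(C)C=C(C=[N+](C)C)C(=O)OCc1ccccc1.F[P-](F)(F)(F)(F)F
A4 | alternative 2 | benzyl 3,5-bis(benzyloxy)-4-{[2,2-diphenyl-7-{[3,4,5-tris(benzyloxy)benzoyl]oxy}-1,3-benzodioxole-5-carbonyl]oxy}benzoate | O=C(OCc1ccccc1)c1cc(OCc2ccccc2)c(OC(=O)c2cc(OC(=O)c3cc(OCc4ccccc4)c(OCc4ccccc4)c(OCc4ccccc4)c3)c3OC(c4ccccc4)(c4ccccc4)Oc3c2)c(OCc2ccccc2)c1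
A5 | alternative 2 | 6-bromo-2,2-diphenyl-1,3-benzodioxol-4-yl 3,4,5-tris(benzyloxy)benzoate | Brc1cc(OC(=O)c2cc(OCc3ccccc3)c(OCc3ccccc3)c(OCc3ccccc3)c2)c2OC(c3ccccc3)(c3ccccc3)Oc2c1
A6 | alternative 2 | carbon monoxide | [C-]#[O+]
A7 | alternative 3 | benzyl 3,5-bis(benzyloxy)-4-[3,4-bis(benzyloxy)-5-hydroxybenzoyloxy]benzoate | O=C(OCc1ccccc1)c1cc(OCc2ccccc2)c(OC(=O)c2cc(O)c(OCc3ccccc3)c(OCc3ccccc3)c2)c(OCc2ccccc2)c1
A8 | alternative 3 | 3,4-bis(benzyloxy)furan | c1occ(OCc2ccccc2)c1OCc1ccccc1
A9 | alternative 3 | benzyl 3,5-bis(benzyloxy)-4-(prop-2-ynoyloxy)benzoate | C#CC(=O)Oc1c(OCc2ccccc2)cc(C(=O)OCc2ccccc2)cc1OCc1ccccc1
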